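Assumption: the target is written as its diketo tautomer. It should exist largely as the hydrogen-bonded keto–enol, which is the same compound. "Prenyl" means 3-methylbut-2-enyl throughout.

## Analysis of the target

Target 17 is an open-chain 1,3-diarylpropane-1,3-dione. A C(=O)–CH2–C(=O) chain (C1, C2, C3) joins ring A, a 4-hydroxy-2-methoxy-3-prenylphenyl group on C1, to ring B, a 4-hydroxy-3-prenylphenyl group on C3. There is no stereocenter, and each prenyl double bond ends in two identical methyl groups, so neither configuration nor olefin geometry has to be controlled. The sensitive groups are the two ortho-prenylphenols and the 1,3-diketone. Acid can close an ortho-prenylphenol to a 2,2-dimethylchroman, and electrophilic oxidants, halogenating agents and hydrogenation attack the trisubstituted alkenes. The diketone is acidic, chelating and open to retro-Claisen cleavage by strong nucleophilic base. The difficulty is regiochemical and chemoselective: ring A is contiguously 1,2,3,4-tetrasubstituted with the prenyl group at C3 between OMe at C2 and OH at C4, and two different aroyl groups must be joined through one methylene. The strategy rests on chain C3, the ring B carbonyl carbon, which lies between ring B C1 and chain C2 and is a one-carbon unit at the carbonyl oxidation level, so it can be carbon monoxide. Chain C1 and C2 are then the two carbons of an ethynyl group on ring A C1, and the diketone is a hydrated ynone in which conjugate addition places the heteroatom on the alkyne carbon bound to ring A.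

## Retrosynthetic reasoning

**17 back to 15 (through 16).** The two phenols are masked as methoxymethyl ethers in 16. This acetal is the ortho-directing group needed on ring A and is inert to base, organolithiums and palladium. The chain C1 carbonyl is cut back to the C–N bond of enaminone 15, a vinylogous amide that hydrolyses in the same dilute acid that removes the acetals. The forward step must therefore do three acid-mediated cleavages without touching the prenyl groups.

**15 back to 14.** The C1–N bond is removed to give ynone 14. A secondary amine adds to an ynone only at the alkyne carbon remote from the carbonyl, which here is the carbon bound to ring A. Metal-catalysed hydration is avoided because electrophilic metals could also engage the prenyl alkenes or the ortho-methoxy oxygen.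

**14 back to 5, 13 and 12.** Two bonds are cut at chain C3: ring B C1–C3 and C3–C2. This is the most convergent cut, because C3 then comes from carbon monoxide 13 and the two halves are an aryl iodide 5 and a terminal alkyne 12, both stable and storable. Cutting at the ring A side would need the iodide on the crowded ring A between an alkyne-bearing carbon and OMe. The forward reaction must insert 13 into the aryl–palladium bond before the alkyne is transferred.

**12 back to 11.** The terminal alkyne carbon is removed, leaving aldehyde 11. A one-carbon diazophosphonate homologation under mild base suits a non-enolisable aryl aldehyde with acid-sensitive groups.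

**11 back to 9 (through 10).** The ring C–CHO bond is cut to a C–Br bond. Bromine–lithium exchange gives aryllithium 10 at exactly the carbon that bore bromine, so the aldehyde position is fixed by the commercial bromophenol.

**9 back to 7 and 2 (through 8).** The aryl–CH2 bond of the ring A prenyl group is cut. The carbon between the methoxy and methoxymethoxy groups is the most acidic ring position. A lithium amide deprotonates there to aryllithium 8 without exchanging the bromide, and 8 is alkylated by prenyl bromide 2. The carbanion is meta to bromine, so it has no aryne pathway.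

**7 back to 6.** The acetal O–C bond is cut; 6 is commercial 4-bromo-3-methoxyphenol, which already has the methyl ether, the phenol and the halogen in the right relationship.

**5 back to 4, then to 1 and 2 (through 3).** The acetal is removed to phenol 4, and the aryl–CH2 bond of the ring B prenyl group is cut. Ortho C-alkylation of sodium phenoxide 3 by 2 in a non-polar solvent delivers the linear prenyl group in one step; the para position is blocked by iodine, which is also the handle for the key step.

## Alternatives that were turned down

**Alternative 1:** Ring A is built by a Diels–Alder benzannulation. The disconnection cuts ring A C1–C2 and C5–C6: ketene acetal diene A2 would add to the terminal alkyne of cross-conjugated diynone A3, and loss of methanol would aromatise the adduct to bis-silyl ynone A1.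
- For it: the contiguous substitution pattern of ring A is set by construction, with no metalation next to a halogen. On this point it is stronger than the chosen route.
- Against it: A2 is a fully substituted, hydrolytically labile ketene acetal carrying a prenyl group on an internal diene carbon, and it is hard to make and to hold in the reactive conformation. A3 has two Michael-acceptor alkynes and is prone to polymerisation. The ring B prenyl group still needs the same phenoxide chemistry. A1 is still an ynone, so the hydration endgame is not shortened.
- Comparison: the chosen route buys both rings as arenes and joins them through stable partners in fewer steps.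

**Alternative 2:** The diketone is masked as an isoxazole. The disconnection cuts the bond between chain C1 and C2 plus a C–O bond: the nitrile oxide made by PhI(OAc)2 oxidation of ring A aldoxime A5 would add to ring B alkyne A6 to give 3,5-diarylisoxazole A4. Later N–O reduction and hydrolysis would reveal the diketone.
- For it: no toxic gas is used, there is no competition between carbonylative and direct coupling, the 3,5-regiochemistry with a terminal alkyne is dependable, and A4 is a robust masked diketone. On these points it is as strong or stronger.
- Against it: A6 costs two extra steps from iodide 5 (formylation and homologation), and A5 one more from aldehyde 11. An electrophilic hypervalent iodine oxidant and a nitrile oxide would meet two electron-rich trisubstituted alkenes, and nitrile oxide dimerisation competes. The N–O cleavage cannot be a hydrogenation, so Mo(CO)6 or a similar reagent is needed, followed by the same enaminone hydrolysis as here.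
- Comparison: the chosen route is about three steps shorter and forms two C–C bonds in one operation under non-oxidising conditions.

**Alternative 3:** Both prenyl groups are installed last. The disconnection cuts the two aryl–CH2 bonds: diiodo diketone A8 would undergo a double Negishi coupling with prenylzinc bromide A9, using Pd(OAc)2 and 2-dicyclohexylphosphino-2',6'-bis(dimethylamino)biphenyl, to give A7, the bis-MOM ether of the target (the same compound as 16).
- For it: the acid- and oxidant-sensitive prenyl groups are not carried through the route, and the diketone can come from a classical Claisen condensation. On functional-group exposure it is stronger.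
- Against it: the ring A iodide is flanked by OMe and OMOM, and ligand-controlled linear selectivity is least secure at such di-ortho-substituted sites, so branched "reverse-prenyl" product is a real risk. The acidic diketone would quench A9 or form a chelating zinc enolate, and allylzinc reagents add to ketones. Two couplings must both succeed, and A8 needs a regioselective iodination of ring A.
- Comparison: the chosen route introduces each prenyl group by alkylation with prenyl bromide at a carbon nucleophile, where linear regiochemistry is not in question, and puts the route risk into a single coupling of simple partners.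

Key step: step 7

## Route

Step 1
Reactants: 1 4-iodophenol; 2 prenyl bromide (1-bromo-3-methylbut-2-ene)
Product: 4 4-iodo-2-(3-methylbut-2-enyl)phenol, via sodium 4-iodophenoxide 3 (not isolated)
Conditions: NaH (1.05 equiv), toluene, 0 °C → rt; then 2 (1.0 equiv), rt
Reagents that add atoms: none
Why: Ortho C-alkylation of a phenoxide: in a non-polar solvent the sodium phenoxide reacts as a tight, aggregated ion pair with shielded oxygen, so the allylic bromide is attacked through the ortho carbon at its unhindered CH2 end, and rearomatisation restores the phenol. The para position is blocked by iodine, which is inert to NaH.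

Step 2
Reactants: 4 4-iodo-2-(3-methylbut-2-enyl)phenol
Product: 5 4-iodo-1-(methoxymethoxy)-2-(3-methylbut-2-enyl)benzene
Conditions: MOMCl, i-Pr2NEt, CH2Cl2, 0 °C → rt
Reagents that add atoms: chloromethyl methyl ether (MOMCl), COCCl
Why: Standard O-alkylation of a phenol to its methoxymethyl acetal; the amine base takes up HCl, so the prenyl group never sees acid.

Step 3
Reactants: 6 4-bromo-3-methoxyphenol
Product: 7 1-bromo-2-methoxy-4-(methoxymethoxy)benzene
Conditions: MOMCl, i-Pr2NEt, CH2Cl2, 0 °C → rt
Reagents that add atoms: chloromethyl methyl ether (MOMCl), COCCl
Why: The same acetal protection; it also installs the stronger of the two ortho-directing groups needed in step 4.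

Step 4
Reactants: 7 1-bromo-2-methoxy-4-(methoxymethoxy)benzene; 2 prenyl bromide
Product: 9 1-bromo-2-methoxy-4-(methoxymethoxy)-3-(3-methylbut-2-enyl)benzene, via aryllithium 8 (not isolated)
Conditions: LDA (1.1 equiv), THF, −78 °C; CuBr·SMe2 (0.2 equiv), 2 (1.3 equiv), −78 → 0 °C
Reagents that add atoms: none
Why: Directed ortho metalation: the C–H between OMe and OMOM is the most acidic ring position, and a lithium amide deprotonates it rather than exchanging the bromide; the carbanion is meta to bromine and cannot eliminate to an aryne. Copper-mediated allylic substitution at the CH2 terminus of the bromide gives the linear prenyl arene.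

Step 5
Reactants: 9 1-bromo-2-methoxy-4-(methoxymethoxy)-3-(3-methylbut-2-enyl)benzene
Product: 11 2-methoxy-4-(methoxymethoxy)-3-(3-methylbut-2-enyl)benzaldehyde, via aryllithium 10 (not isolated)
Conditions: n-BuLi (1.1 equiv), THF, −78 °C; DMF (3 equiv), −78 °C → rt; H2O
Reagents that add atoms: N,N-dimethylformamide (DMF), CN(C)C=O
Why: Bromine–lithium exchange at −78 °C is far faster than any deprotonation, and formylation of an aryllithium with a formamide is a standard aldehyde synthesis; the ethers and the prenyl group are inert.

Step 6
Reactants: 11 2-methoxy-4-(methoxymethoxy)-3-(3-methylbut-2-enyl)benzaldehyde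
Product: 12 1-ethynyl-2-methoxy-4-(methoxymethoxy)-3-(3-methylbut-2-enyl)benzene
Conditions: Ohira–Bestmann reagent (1.3 equiv), K2CO3 (2 equiv), MeOH, 0 °C → rt
Reagents that add atoms: dimethyl (1-diazo-2-oxopropyl)phosphonate (Ohira–Bestmann reagent), COP(=O)(OC)C(=[N+]=[N-])C(C)=O
Why: Seyferth–Gilbert homologation in its Ohira–Bestmann form turns a non-enolisable aryl aldehyde into the terminal alkyne under mild base, which leaves the acetal, the methyl ether and the prenyl group untouched.

Step 7
Reactants: 5 4-iodo-1-(methoxymethoxy)-2-(3-methylbut-2-enyl)benzene; 13 carbon monoxide; 12 1-ethynyl-2-methoxy-4-(methoxymethoxy)-3-(3-methylbut-2-enyl)benzene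
Product: 14 3-[2-methoxy-4-(methoxymethoxy)-3-(3-methylbut-2-enyl)phenyl]-1-[4-(methoxymethoxy)-3-(3-methylbut-2-enyl)phenyl]prop-2-yn-1-one
Conditions: PdCl2(PPh3)2 (5 mol %), Et3N (3 equiv), CO (1 atm, balloon), THF/H2O (4:1), rt; 12 added slowly; no copper co-catalyst
Reagents that add atoms: none
Why: This is a carbonylative Sonogashira coupling, a known three-component reaction of aryl iodides, carbon monoxide and terminal arylalkynes. PdCl2(PPh3)2 is reduced in the flask (by CO with water and amine) to zerovalent palladium, which inserts into the C–I bond of 5. Under 1 atm of CO the arylpalladium iodide binds CO and the aryl group migrates to give an aroylpalladium iodide. Alkyne 12 is then deprotonated by Et3N and transferred to palladium, and reductive elimination forms the carbonyl–alkynyl bond and returns zerovalent palladium. Two skeletal bonds form (ring B C1–C3 and C3–C2); no ring closes and no stereocenter is created. The selectivity needed is CO insertion before alkynyl transfer: the para-alkoxy group makes the aryl group of 5 a good migrating group, and the absence of copper together with slow addition of 12 keeps alkynyl transfer slow. The medium is weakly basic, so both acetals and both prenyl groups should survive, and Et3N, being tertiary, cannot add to the ynone.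

Step 8
Reactants: 14 the bis-MOM ynone
Product: 15 (E)-3-[2-methoxy-4-(methoxymethoxy)-3-(3-methylbut-2-enyl)phenyl]-1-[4-(methoxymethoxy)-3-(3-methylbut-2-enyl)phenyl]-3-(pyrrolidin-1-yl)prop-2-en-1-one
Conditions: pyrrolidine (1.5 equiv), EtOH, rt
Reagents that add atoms: pyrrolidine, C1CCNC1
Why: Conjugate (aza-Michael) addition of a secondary amine to an ynone; nitrogen adds to the alkyne carbon bound to ring A, which brings that carbon to the carbonyl oxidation level. The E enaminone is expected, but its geometry is of no consequence because step 9 removes the double bond.

Step 9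
Reactants: 15 the enaminone
Product: 17 1-[4-hydroxy-2-methoxy-3-(3-methylbut-2-enyl)phenyl]-3-[4-hydroxy-3-(3-methylbut-2-enyl)phenyl]propane-1,3-dione (the target), via bis-MOM diketone 16 (not isolated)
Conditions: 2 M aq HCl, MeOH/THF, rt → 45 °C
Reagents that add atoms: water, O
Why: Acid hydrolysis of the vinylogous amide (C-protonation, attack of water, loss of the amine) gives the 1,3-diketone, and the same medium cleaves both aryl methoxymethyl acetals. Both phenols are para to a carbonyl group, so their acetals cleave readily and the freed, weakly nucleophilic phenols should not add to the prenyl alkenes in dilute acid; ring A has OMe, not OH, ortho to its carbonyl, so no chromone can form.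

## Compound list

1 | 4-iodophenol | Oc1ccc(I)cc1 | starting material
2 | prenyl bromide (1-bromo-3-methylbut-2-ene) | CC(C)=CCBr | starting material
3 | sodium 4-iodophenoxide | [Na+].[O-]c1ccc(I)cc1 | intermediate (not isolated)
4 | 4-iodo-2-(3-methylbut-2-enyl)phenol | Oc1ccc(I)cc1CC=C(C)C | intermediate
5 | 4-iodo-1-(methoxymethoxy)-2-(3-methylbut-2-enyl)benzene | COCOc1ccc(I)cc1CC=C(C)C | intermediate
6 | 4-bromo-3-methoxyphenol | COc1cc(O)ccc1Br | starting material
7 | 1-bromo-2-methoxy-4-(methoxymethoxy)benzene | COCOc1ccc(Br)c(OC)c1 | intermediate
8 | [3-bromo-2-methoxy-6-(methoxymethoxy)phenyl]lithium | [Li]c1c(OCOC)ccc(Br)c1OC | intermediate (not isolated)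
9 | 1-bromo-2-methoxy-4-(methoxymethoxy)-3-(3-methylbut-2-enyl)benzene | COCOc1ccc(Br)c(OC)c1CC=C(C)C | intermediate
10 | [2-methoxy-4-(methoxymethoxy)-3-(3-methylbut-2-enyl)phenyl]lithium | [Li]c1ccc(OCOC)c(CC=C(C)C)c1OC | intermediate (not isolated)
11 | 2-methoxy-4-(methoxymethoxy)-3-(3-methylbut-2-enyl)benzaldehyde | O=Cc1ccc(OCOC)c(CC=C(C)C)c1OC | intermediate
12 | 1-ethynyl-2-methoxy-4-(methoxymethoxy)-3-(3-methylbut-2-enyl)benzene | C#Cc1ccc(OCOC)c(CC=C(C)C)c1OC | intermediate
13 | carbon monoxide | [C-]#[O+] | starting material
14 | 3-[2-methoxy-4-(methoxymethoxy)-3-(3-methylbut-2-enyl)phenyl]-1-[4-(methoxymethoxy)-3-(3-methylbut-2-enyl)phenyl]prop-2-yn-1-one | COc1c(C#CC(=O)c2ccc(OCOC)c(CC=C(C)C)c2)ccc(OCOC)c1CC=C(C)C | intermediate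
15 | (E)-3-[2-methoxy-4-(methoxymethoxy)-3-(3-methylbut-2-enyl)phenyl]-1-[4-(methoxymethoxy)-3-(3-methylbut-2-enyl)phenyl]-3-(pyrrolidin-1-yl)prop-2-en-1-one | COc1c(/C(=C\C(=O)c2ccc(OCOC)c(CC=C(C)C)c2)N2CCCC2)ccc(OCOC)c1CC=C(C)C | intermediate
16 | 1-[2-methoxy-4-(methoxymethoxy)-3-(3-methylbut-2-enyl)phenyl]-3-[4-(methoxymethoxy)-3-(3-methylbut-2-enyl)phenyl]propane-1,3-dione | COc1c(C(=O)CC(=O)c2ccc(OCOC)c(CC=C(C)C)c2)ccc(OCOC)c1CC=C(C)C | intermediate (not isolated)
17 | 1-[4-hydroxy-2-methoxy-3-(3-methylbut-2-enyl)phenyl]-3-[4-hydroxy-3-(3-methylbut-2-enyl)phenyl]propane-1,3-dione | COc1c(C(=O)CC(=O)c2ccc(O)c(CC=C(C)C)c2)ccc(O)c1CC=C(C)C | target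

## Step count and risk

Total: 9 steps. Longest linear sequence: 7 steps (steps 3 to 9, from 6); the ring B branch is 2 steps (steps 1 and 2).

**Step 7 (key step).** The likeliest failure is alkynyl transfer to the arylpalladium intermediate before CO insertion, which would give direct aryl–alkynyl coupling. Slow turnover is also possible if CO saturates the catalyst. The fallback sets out from 5 and 12 and returns at 14. Iodine–magnesium exchange of 5 (i-PrMgCl·LiCl, THF, −20 °C) and quenching with DMF would give 4-(methoxymethoxy)-3-(3-methylbut-2-enyl)benzaldehyde F1. Alkyne 12, deprotonated with n-BuLi at −78 °C, would add to F1 to give the racemic propargylic alcohol F2. MnO2 in CH2Cl2 would oxidise F2 to 14, which also removes its stereocenter. This costs two more steps but uses no gas and has no competing coupling.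

**Step 4.** The deprotonation may be incomplete, or the base may remove the proton ortho to bromine, leading to aryne formation or halogen migration. The fallback sets out from 7 and returns at 11, replacing steps 4 and 5 and reversing their order. Bromine–lithium exchange of 7 (n-BuLi, THF, −78 °C) and DMF would give 2-methoxy-4-(methoxymethoxy)benzaldehyde F3. Its formyl group would be masked in the flask by adding lithium 4-methylpiperazin-1-ide, giving the lithium α-amino alkoxide F4. n-BuLi would then deprotonate this bromine-free arene between its two ether oxygens, CuBr·SMe2 and 2 would introduce the prenyl group, and aqueous work-up would release the formyl group to give 11.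

**Step 1.** O-alkylation and a second C-alkylation may compete, and conversion may stall in the heterogeneous medium, so a modest yield must be accepted. The fallback sets out from 1 and returns at 5, replacing steps 1 and 2. O-allylation (allyl bromide, K2CO3, acetone) would give 1-iodo-4-(prop-2-enyloxy)benzene F5. Aromatic Claisen rearrangement (N,N-diethylaniline, about 200 °C) would give 4-iodo-2-(prop-2-enyl)phenol F6, and MOM protection would give 4-iodo-1-(methoxymethoxy)-2-(prop-2-enyl)benzene F7. Cross-metathesis of F7 with excess 2-methyl-2-butene and second-generation Grubbs catalyst would convert the allyl into the prenyl group and give 5. This is two steps longer, but ortho regiochemistry is fixed by the sigmatropic shift.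

**Step 9.** The freed phenol may add to the prenyl double bond under acid (chroman formation), or the alkene may be hydrated before both acetals are gone. The fallback sets out from 15 and returns at 17. The enaminone would first be hydrolysed under very mild conditions (aqueous oxalic acid, THF, rt) and 16 isolated. The acetals would then be removed without Brønsted acid by silyl transfer (TMSOTf, 2,2'-bipyridyl, CH2Cl2, 0 °C), which should give the bis(trimethylsilyl) ether F8. Water would cleave F8 to 17.

## Further compounds

F1 | step 7 | 4-(methoxymethoxy)-3-(3-methylbut-2-enyl)benzaldehyde | COCOc1ccc(C=O)cc1CC=C(C)C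
F2 | step 7 | racemic 3-[2-methoxy-4-(methoxymethoxy)-3-(3-methylbut-2-enyl)phenyl]-1-[4-(methoxymethoxy)-3-(3-methylbut-2-enyl)phenyl]prop-2-yn-1-ol | COc1c(C#CC(O)c2ccc(OCOC)c(CC=C(C)C)c2)ccc(OCOC)c1CC=C(C)C
F3 | step 4 | 2-methoxy-4-(methoxymethoxy)benzaldehyde | COCOc1ccc(C=O)c(OC)c1
F4 | step 4 | racemic lithium [2-methoxy-4-(methoxymethoxy)phenyl](4-methylpiperazin-1-yl)methanolate | [Li+].[O-]C(c1ccc(OCOC)cc1OC)N1CCN(C)CC1
F5 | step 1 | 1-iodo-4-(prop-2-enyloxy)benzene | C=CCOc1ccc(I)cc1
F6 | step 1 | 4-iodo-2-(prop-2-enyl)phenol | C=CCc1cc(I)ccc1O
F7 | step 1 | 4-iodo-1-(methoxymethoxy)-2-(prop-2-enyl)benzene | C=CCc1cc(I)ccc1OCOC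
F8 | step 9 | 1-[2-methoxy-3-(3-methylbut-2-enyl)-4-(trimethylsilyloxy)phenyl]-3-[3-(3-methylbut-2-enyl)-4-(trimethylsilyloxy)phenyl]propane-1,3-dione | COc1c(C(=O)CC(=O)c2ccc(O[Si](C)(C)C)c(CC=C(C)C)c2)ccc(O[Si](C)(C)C)c1CC=C(C)C
A1 | alternative 1 | 1-[4-(tert-butyldimethylsilyloxy)-2-methoxy-3-(3-methylbut-2-enyl)phenyl]-3-[4-(tert-butyldimethylsilyloxy)-3-(3-methylbut-2-enyl)phenyl]prop-2-yn-1-one | COc1c(C(=O)C#Cc2ccc(O[Si](C)(C)C(C)(C)C)c(CC=C(C)C)c2)ccc(O[Si](C)(C)C(C)(C)C)c1CC=C(C)C
A2 | alternative 1 | 3-(tert-butyldimethylsilyloxy)-1,1-dimethoxy-2-(3-methylbut-2-enyl)buta-1,3-diene | COC(OC)=C(CC=C(C)C)C(=C)O[Si](C)(C)C(C)(C)C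
A3 | alternative 1 | 1-[4-(tert-butyldimethylsilyloxy)-3-(3-methylbut-2-enyl)phenyl]penta-1,4-diyn-3-one | C#CC(=O)C#Cc1ccc(O[Si](C)(C)C(C)(C)C)c(CC=C(C)C)c1
A4 | alternative 2 | 3-[2-methoxy-4-(methoxymethoxy)-3-(3-methylbut-2-enyl)phenyl]-5-[4-(methoxymethoxy)-3-(3-methylbut-2-enyl)phenyl]isoxazole | COc1c(-c2cc(-c3ccc(OCOC)c(CC=C(C)C)c3)on2)ccc(OCOC)c1CC=C(C)C
A5 | alternative 2 | (E)-2-methoxy-4-(methoxymethoxy)-3-(3-methylbut-2-enyl)benzaldehyde oxime | O/N=C/c1ccc(OCOC)c(CC=C(C)C)c1OC
A6 | alternative 2 | 4-ethynyl-1-(methoxymethoxy)-2-(3-methylbut-2-enyl)benzene | C#Cc1ccc(OCOC)c(CC=C(C)C)c1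
A7 | alternative 3 | 1-[2-methoxy-4-(methoxymethoxy)-3-(3-methylbut-2-enyl)phenyl]-3-[4-(methoxymethoxy)-3-(3-methylbut-2-enyl)phenyl]propane-1,3-dione (identical with 16) | COc1c(C(=O)CC(=O)c2ccc(OCOC)c(CC=C(C)C)c2)ccc(OCOC)c1CC=C(C)C
A8 | alternative 3 | 1-[3-iodo-2-methoxy-4-(methoxymethoxy)phenyl]-3-[3-iodo-4-(methoxymethoxy)phenyl]propane-1,3-dione | COc1c(C(=O)CC(=O)c2ccc(OCOC)c(I)c2)ccc(OCOC)c1I
A9 | alternative 3 | prenylzinc bromide | CC(C)=CC[Zn]Br
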